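How much Z stands in the flask after 5.0 min, and how much Q has reacted by then?

| setting | Saturday's | Thursday's | flask |
|---|---|---|---|
| Q | 0.12 M | 0.12 M | 0.12 M |
| E | 0.47 equiv | 0.71 equiv | 0.950 equiv |
| remark | run made earlier | run made earlier |  |
| time |  |  | 5.0 min |
| volume of the second phase over the first |  |  | 1.0 |

| run | time / min | Z / % | Q / % |
|---|---|---|---|
| Saturday's | 0.333 | 0.5 | 96.9 |
| Saturday's | 1.00 | 2.1 | 89.3 |
| Saturday's | 2.00 | 4.3 | 81.3 |
| Saturday's | 2.50 | 7.1 | 77.2 |
| Saturday's | 4.00 | 11.3 | 67.9 |
| Saturday's | 5.00 | 12.5 | 65.4 |
| Thursday's | 0.417 | 1.6 | 95.7 |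
| Thursday's | 0.667 | 2.2 | 93.5 |
| Thursday's | 1.00 | 1.9 | 88.3 |
| Thursday's | 2.00 | 7.6 | 78.4 |
| Thursday's | 3.00 | 10.9 | 69.3 |
| Thursday's | 5.00 | 18.3 | 59.8 |

(readings scatter by 0.5 percentage points)

- amount of Z at 5.0 min, in percent of the Q charged
- part of the Q charged that has reacted at 5.0 min

- in the second phase: E; everything else is in the first
- charges count per volume of the first phase; a concentration in a rate is the amount of a species over the volume of its own phase; every rate counts per litre of the first phase
- the numbers in the tables scatter by 0.5 percentage points (one standard deviation)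
- the earlier runs hold the two phases in the same ratio of volumes as the flask asked about
- what has gone from Q into another species counts as reacted, even if it can come back

I count lifetimes, fastest clock first. In both runs some Q is missing without appearing as Z, and I call this part the store. Its early loss gives a lifetime of about 10.4 min. At 5.00 min the store reads 22.1 % on Saturday and 21.9 % on Thursday, although E differs. So I carry 22.0 % to the flask.

Z is the next clock. I take a first-order rate of Z from the final Z of each run and divide it by the [E] charged. This gives 0.474 /M/min on Saturday and 0.474 /M/min on Thursday. I keep their mean, the Z constant w = 0.474 /M/min.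

With [E] treated as constant, my lifetime of Q on its way to Z in the flask is 18.5 min. That is slower than the store and longer than the run. The flask's run therefore lasts 0.270 of a lifetime. My reckoning gives 23.7 % of Z, and adding the store gives 45.7 % reacted.

The forecast says 23 % and 42 %, on the ground that “Z formation, 12.5 versus 18.3 at 5 min, scales with E”, and my figures stand above both.

The flask gives 21.8 % of Z and 45.1 % reacted.

    G ⇌ E, rate k1*([G] - [E]/K1) per volume of the first phase (partition coefficient = 0.460, kL = 0.270 /min)
    Q + G → Z (k = 1.60 /M/min)
    G + Z → L (k = 1.50 /M/min)
    Q ⇌ D (K = 0.350, k = 0.110 /min)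

In this flask, the count of 0.270 lifetimes read Z as 23.7 %, against 21.8 %. The neighbour flask has 0.48 M of Q at the same equivalents and time. Its lifetime of Q on the way to Z, reckoned the same way, is 4.63 min, shorter than the run. Its count is 1.08, which reads Z as 66.1 %. The neighbour flask gives 32.1 % of Z and 17.1 % of L, together 49.2 %, less than the count reads, and has 63.6 % reacted.

The runs are calculated for an exercise, and the scatter is random.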